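**Retrosynthetic overview**

1. The target, robinetinidol-(4α→6)-gallocatechin, is unmasked by one hydrogenolysis; the interflavan C4–C6 bond and the C3/C4 stereocentres come from anti epoxidation of a (2S)-flav-3-ene and anti Friedel–Crafts opening by C8-bromo-capped penta-O-benzyl-(+)-gallocatechin.
2. The flav-3-ene is disconnected at O1–C8a of the upper unit: ring A is carried as a non-aromatic quinone monoketal carbinol, and one acid-mediated operation (ketal hydrolysis, oxa-Michael addition of the C2 hydroxyl to C8a, dehydration) closes ring C and aromatizes ring A.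
3. Enabling feature: upper ring A bears oxygen only at C8a (O1) and C7, with C7 para to C4a and meta to C8a and no oxygen at C5. Ring A therefore maps onto a mirror-symmetric 4-substituted 4-hydroxycyclohexa-2,5-dienone: C7 is the carbonyl, C8a and C5 are equivalent β-carbons, and the C4a hydroxyl is the leaving group that restores aromaticity.
4. The cyclization precursor is assembled from 3,4,5-tris(benzyloxy)benzaldehyde, trimethylsilylacetylene and 4,4-dimethoxycyclohexa-2,5-dien-1-one by asymmetric alkynylation (sets C2), acetylide 1,2-addition and Lindlar reduction.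
5. Ring order: ring B and the whole lower unit (rings D, E, F) are bought; ring C closes and ring A becomes aromatic in the same step; no other ring is formed.

Key step: step 5

Assumption: the (S,S) enantiomer of ProPhenol is taken to deliver the carbinol configuration needed in step 1; should the sense of induction for this aldehyde be opposite, the (R,R) ligand is used and nothing else changes.

**Route**

Step 1
Reactants: 1 3,4,5-tris(benzyloxy)benzaldehyde; 2 trimethylsilylacetylene
Product: 3 (R)-1-[3,4,5-tris(benzyloxy)phenyl]-3-(trimethylsilyl)prop-2-yn-1-ol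
Conditions: Me2Zn (3 equiv), (S,S)-ProPhenol (10 mol %), Ph3PO (20 mol %), toluene, 0 °C to rt; aq NH4Cl
Reagents that add atoms: none
Why: Zinc alkynylide addition under dinuclear zinc–ProPhenol catalysis (catalytic asymmetric alkynylation of an aryl aldehyde) should set the carbinol carbon, the future C2, by catalyst control of the aldehyde face.

Step 2
Reactants: 3 (R)-1-[3,4,5-tris(benzyloxy)phenyl]-3-(trimethylsilyl)prop-2-yn-1-ol
Product: 4 (S)-1-[3,4,5-tris(benzyloxy)phenyl]prop-2-yn-1-ol
Conditions: K2CO3 (0.2 equiv), MeOH–THF, rt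
Reagents that add atoms: none
Why: Base-catalysed methanolysis of the alkynyl C–Si bond (protodesilylation) should leave the carbinol centre and the benzyl ethers untouched; the descriptor changes from R to S only because the priority of the alkynyl group drops.

Step 3
Reactants: 4 (S)-1-[3,4,5-tris(benzyloxy)phenyl]prop-2-yn-1-ol; 5 4,4-dimethoxycyclohexa-2,5-dien-1-one
Product: 6 1-{(3R)-3-hydroxy-3-[3,4,5-tris(benzyloxy)phenyl]prop-1-yn-1-yl}-4,4-dimethoxycyclohexa-2,5-dien-1-ol
Conditions: n-BuLi (2.1 equiv), THF, −78 °C; then 5, −78 to −40 °C; aq NH4Cl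
Reagents that add atoms: none
Why: The alkoxide–acetylide dianion should add 1,2 to the carbonyl of the quinone monoketal (acetylide addition to a cross-conjugated dienone), installing ring A as a symmetric non-aromatic ring whose new carbinol carbon (C4a) carries two identical arms and is no stereocentre.

Step 4
Reactants: 6 1-{(3R)-3-hydroxy-3-[3,4,5-tris(benzyloxy)phenyl]prop-1-yn-1-yl}-4,4-dimethoxycyclohexa-2,5-dien-1-ol
Product: 7 1-{(1Z,3S)-3-hydroxy-3-[3,4,5-tris(benzyloxy)phenyl]prop-1-en-1-yl}-4,4-dimethoxycyclohexa-2,5-dien-1-ol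
Conditions: H2 (1 atm), Pd/CaCO3 poisoned with Pb(OAc)2 (Lindlar catalyst), quinoline, EtOAc, rt
Reagents that add atoms: none
Why: Lindlar semihydrogenation should add H2 syn to the alkyne only, giving the Z alkene that brings the C2 hydroxyl within reach of ring A while the ring alkenes, the ketal and the benzyl ethers are left alone.

Step 5
Reactants: 7 1-{(1Z,3S)-3-hydroxy-3-[3,4,5-tris(benzyloxy)phenyl]prop-1-en-1-yl}-4,4-dimethoxycyclohexa-2,5-dien-1-ol
Product: 10 (S)-2-[3,4,5-tris(benzyloxy)phenyl]-2H-chromen-7-ol, via p-quinol 8 (not isolated), via cis-fused oxa-Michael adduct 9 (not isolated)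
Conditions: (PhO)2P(O)OH (10 mol %), H2O (3 equiv), CH2Cl2, 0 °C to rt, then 35 °C until 8 and 9 are consumed
Reagents that add atoms: water, O
Why: The acid should first hydrolyse the very labile dimethyl ketal of 7 to the p-quinol 8, whose C7 carbonyl makes C8a a Michael acceptor; the C2 hydroxyl, held close by the Z alkene, should add there to give the cis-fused enone 9, and loss of the doubly allylic C4a hydroxyl as water together with the C8a proton should aromatize ring A, the C7 carbonyl emerging as the free 7-OH of 10. The closest known reaction types are the acid-catalysed intramolecular oxa-Michael addition of tethered alcohols to 4-substituted cyclohexa-2,5-dienones and the dehydrative rearomatization of p-quinol conjugate adducts to meta-substituted phenols. Ring C closes in a 6-exo-trig mode (O1 onto C8a of the C8a=C8 enone bond), while ring A is not closed but aromatized. No lasting stereocentre is created, since C4a and C8a of 9 become sp2, and C2 keeps its configuration because its C–O bond is never broken. The step needs O1 to end up ortho to C4a and meta to the C7 oxygen, which the mirror symmetry of the dienone secures because attack at either β-carbon gives the same phenol. It also needs hydrolysis to precede any ionization, which is secured by the lability of the quinone monoketal, the reluctance of the quinol hydroxyl to ionize (it would give a phenoxenium ion) and the mildness of the phosphoric acid, chosen to spare the acid-sensitive 2-aryl-2H-chromene.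

Step 6
Reactants: 10 (S)-2-[3,4,5-tris(benzyloxy)phenyl]-2H-chromen-7-ol
Product: 11 (S)-7-(benzyloxy)-2-[3,4,5-tris(benzyloxy)phenyl]-2H-chromene
Conditions: BnBr (1.2 equiv), K2CO3, DMF, rt
Reagents that add atoms: benzyl bromide, BrCc1ccccc1
Why: Williamson etherification of the only free hydroxyl, a phenol, should cap O7 so that the later epoxide cannot collapse to a neutral quinone methide.

Step 7
Reactants: 12 (+)-gallocatechin
Product: 13 (2R,3S)-5,7-bis(benzyloxy)-2-[3,4,5-tris(benzyloxy)phenyl]chroman-3-ol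
Conditions: BnBr (5.5 equiv), K2CO3, DMF, 0 °C to rt, under argon
Reagents that add atoms: benzyl bromide, BrCc1ccccc1
Why: Carbonate-mediated Williamson etherification should be selective for the five phenols over the aliphatic 3-OH, and the weak base should avoid epimerization at C2.

Step 8
Reactants: 13 (2R,3S)-5,7-bis(benzyloxy)-2-[3,4,5-tris(benzyloxy)phenyl]chroman-3-ol
Product: 14 (2R,3S)-5,7-bis(benzyloxy)-8-bromo-2-[3,4,5-tris(benzyloxy)phenyl]chroman-3-ol
Conditions: NBS (1.0 equiv), CH2Cl2, −20 °C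
Reagents that add atoms: N-bromosuccinimide, O=C1CCC(=O)N1Br
Why: Electrophilic aromatic bromination of the phloroglucinol-type ring D should occur at C8, the more reactive free position of 5,7-di-O-alkyl flavan-3-ols, leaving C6 as the only nucleophilic ring carbon.

Step 9
Reactants: 11 (S)-7-(benzyloxy)-2-[3,4,5-tris(benzyloxy)phenyl]-2H-chromene; 14 (2R,3S)-5,7-bis(benzyloxy)-8-bromo-2-[3,4,5-tris(benzyloxy)phenyl]chroman-3-ol
Product: 16 7,3′,4′,5′-tetra-O-benzylrobinetinidol-(4α→6)-[8-bromo-5,7,3′,4′,5′-penta-O-benzylgallocatechin], via epoxide 15 (not isolated)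
Conditions: DMDO (1.1 equiv), acetone–CH2Cl2, −40 °C; volatiles removed cold; then 14 (2 equiv), BF3·OEt2 (0.3 equiv), CH2Cl2, −78 to −30 °C
Reagents that add atoms: dimethyldioxirane, CC1(C)OO1
Why: DMDO should epoxidize the electron-rich chromene alkene anti to the C2 aryl group (sets C3), and Friedel–Crafts opening of the epoxide at the benzylic, para-benzyloxy-activated C4, anti to the epoxide oxygen, by the only free ring D carbon of 14 should give the 3,4-trans, 4→6 linked product (sets C4).

Step 10
Reactants: 16 7,3′,4′,5′-tetra-O-benzylrobinetinidol-(4α→6)-[8-bromo-5,7,3′,4′,5′-penta-O-benzylgallocatechin]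
Product: 17 robinetinidol-(4α→6)-gallocatechin
Conditions: H2 (1 atm), Pd(OH)2/C, Et3N (1.5 equiv), THF–MeOH, rt; filtration under argon
Reagents that add atoms: none
Why: Catalytic hydrogenolysis should cleave the nine benzyl ethers and, with Et3N as acid acceptor, the C8–Br bond, while the ring ethers, the interflavan bond and the five stereocentres should survive as they do in standard proanthocyanidin deprotections.

**Compound list**

1 | 3,4,5-tris(benzyloxy)benzaldehyde | O=Cc1cc(OCc2ccccc2)c(OCc2ccccc2)c(OCc2ccccc2)c1 | starting material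
2 | trimethylsilylacetylene | C#C[Si](C)(C)C | starting material
3 | (R)-1-[3,4,5-tris(benzyloxy)phenyl]-3-(trimethylsilyl)prop-2-yn-1-ol | O[C@H](c1cc(OCc2ccccc2)c(OCc2ccccc2)c(OCc2ccccc2)c1)C#C[Si](C)(C)C | intermediate
4 | (S)-1-[3,4,5-tris(benzyloxy)phenyl]prop-2-yn-1-ol | O[C@H](c1cc(OCc2ccccc2)c(OCc2ccccc2)c(OCc2ccccc2)c1)C#C | intermediate
5 | 4,4-dimethoxycyclohexa-2,5-dien-1-one (p-benzoquinone mono(dimethyl ketal)) | O=C1C=CC(OC)(OC)C=C1 | starting material
6 | 1-{(3R)-3-hydroxy-3-[3,4,5-tris(benzyloxy)phenyl]prop-1-yn-1-yl}-4,4-dimethoxycyclohexa-2,5-dien-1-ol | O[C@H](c1cc(OCc2ccccc2)c(OCc2ccccc2)c(OCc2ccccc2)c1)C#CC1(O)C=CC(OC)(OC)C=C1 | intermediate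
7 | 1-{(1Z,3S)-3-hydroxy-3-[3,4,5-tris(benzyloxy)phenyl]prop-1-en-1-yl}-4,4-dimethoxycyclohexa-2,5-dien-1-ol | O[C@H](c1cc(OCc2ccccc2)c(OCc2ccccc2)c(OCc2ccccc2)c1)/C=C\C1(O)C=CC(OC)(OC)C=C1 | intermediate
8 | 4-hydroxy-4-{(1Z,3S)-3-hydroxy-3-[3,4,5-tris(benzyloxy)phenyl]prop-1-en-1-yl}cyclohexa-2,5-dien-1-one (p-quinol) | O[C@H](c1cc(OCc2ccccc2)c(OCc2ccccc2)c(OCc2ccccc2)c1)/C=C\C1(O)C=CC(=O)C=C1 | intermediate (not isolated)
9 | (2S)-4a-hydroxy-2-[3,4,5-tris(benzyloxy)phenyl]-4a,8a-dihydro-2H-chromen-7(8H)-one, cis-fused; both C4a/C8a diastereomers converge, so these two centres are left open | O=C1C=CC2(O)C=C[C@@H](c3cc(OCc4ccccc4)c(OCc4ccccc4)c(OCc4ccccc4)c3)OC2C1 | intermediate (not isolated)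
10 | (S)-2-[3,4,5-tris(benzyloxy)phenyl]-2H-chromen-7-ol | Oc1ccc2c(c1)O[C@H](c1cc(OCc3ccccc3)c(OCc3ccccc3)c(OCc3ccccc3)c1)C=C2 | intermediate
11 | (S)-7-(benzyloxy)-2-[3,4,5-tris(benzyloxy)phenyl]-2H-chromene | c1(OCc3ccccc3)ccc2c(c1)O[C@H](c1cc(OCc3ccccc3)c(OCc3ccccc3)c(OCc3ccccc3)c1)C=C2 | intermediate
12 | (+)-gallocatechin, (2R,3S)-2-(3,4,5-trihydroxyphenyl)chromane-3,5,7-triol | c1c(O)cc2c(c1O)C[C@H](O)[C@@H](c1cc(O)c(O)c(O)c1)O2 | starting material
13 | (2R,3S)-5,7-bis(benzyloxy)-2-[3,4,5-tris(benzyloxy)phenyl]chroman-3-ol | c1c(OCc3ccccc3)cc2c(c1OCc3ccccc3)C[C@H](O)[C@@H](c1cc(OCc3ccccc3)c(OCc3ccccc3)c(OCc3ccccc3)c1)O2 | intermediate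
14 | (2R,3S)-5,7-bis(benzyloxy)-8-bromo-2-[3,4,5-tris(benzyloxy)phenyl]chroman-3-ol | c1c(OCc3ccccc3)c(Br)c2c(c1OCc3ccccc3)C[C@H](O)[C@@H](c1cc(OCc3ccccc3)c(OCc3ccccc3)c(OCc3ccccc3)c1)O2 | intermediate
15 | (2R,3S,4S)-7-(benzyloxy)-3,4-epoxy-2-[3,4,5-tris(benzyloxy)phenyl]chromane (epoxide oxygen anti to the C2 aryl group) | c1(OCc3ccccc3)ccc2c(c1)O[C@H](c1cc(OCc3ccccc3)c(OCc3ccccc3)c(OCc3ccccc3)c1)[C@H]1O[C@H]12 | intermediate (not isolated)
16 | 7,3′,4′,5′-tetra-O-benzylrobinetinidol-(4α→6)-[8-bromo-5,7,3′,4′,5′-penta-O-benzylgallocatechin]; upper unit 2R,3S,4S, lower unit 2R,3S | c1(OCc3ccccc3)ccc2c(c1)O[C@H](c1cc(OCc3ccccc3)c(OCc3ccccc3)c(OCc3ccccc3)c1)[C@@H](O)[C@@H]2c1c(OCc3ccccc3)c(Br)c2c(c1OCc3ccccc3)C[C@H](O)[C@@H](c1cc(OCc3ccccc3)c(OCc3ccccc3)c(OCc3ccccc3)c1)O2 | intermediate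
17 | robinetinidol-(4α→6)-gallocatechin; upper unit 2R,3S,4S, lower unit 2R,3S | Oc1ccc2c(c1)O[C@H](c1cc(O)c(O)c(O)c1)[C@@H](O)[C@@H]2c1c(O)cc2c(c1O)C[C@H](O)[C@@H](c1cc(O)c(O)c(O)c1)O2 | target

**Count and risks**

Total step count: 10. Longest linear sequence: 8 steps (steps 1 to 6, 9 and 10).

Steps most likely to fail:

Step 5. The acid that drives the cascade may also promote heterolysis of the C2–O bond of the 2-aryl-2H-chromene (loss of configurational integrity at C2, disproportionation of the flavene), or the dehydration of the conjugate adduct may stall. Fallback by known chemistry, with ring A aromatic from the start and the same O1–C8a bond made by metal catalysis: compound 4 is coupled with 4-(benzyloxy)-2-bromo-1-iodobenzene (Ic1ccc(OCc2ccccc2)cc1Br) in a Sonogashira reaction at the iodide (PdCl2(PPh3)2, CuI, Et3N) to give (R)-3-[4-(benzyloxy)-2-bromophenyl]-1-[3,4,5-tris(benzyloxy)phenyl]prop-2-yn-1-ol F1. Lindlar semihydrogenation should then give (1S,2Z)-3-[4-(benzyloxy)-2-bromophenyl]-1-[3,4,5-tris(benzyloxy)phenyl]prop-2-en-1-ol F2, and an intramolecular Ullmann-type O-arylation (CuI, 1,10-phenanthroline, Cs2CO3, toluene, 110 °C) should close ring C and return to the route at compound 11.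

Step 9. The labile para-alkoxyaryl epoxide may rearrange to the flavan-3-one by hydride shift before it is arylated, facial selectivity may be poor in either event, or attack by the hindered, bromine-bearing ring D may be slow. Fallback: compound 11 is dihydroxylated (OsO4 cat., NMO, acetone–H2O) anti to the C2 aryl group to give the stable (2R,3S,4S)-7-(benzyloxy)-2-[3,4,5-tris(benzyloxy)phenyl]chromane-3,4-diol F3. Its C4 carbinol is then ionized with TMSOTf in CH2Cl2 at −78 °C in the presence of 14, so that the para-benzyloxybenzylic cation is captured by C6 of 14 trans to the C3 oxygen (classical flavan-3,4-diol condensation), coming back to the route at compound 16.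

Step 1. Enantiofacial discrimination in the catalytic alkynylation may be insufficient for this electron-rich aryl aldehyde. Fallback: compound 1 is treated with ethynylmagnesium bromide (THF, 0 °C) to give racemic 1-[3,4,5-tris(benzyloxy)phenyl]prop-2-yn-1-ol F4. Lipase-mediated kinetic resolution (Candida antarctica lipase B, vinyl acetate, toluene) should acylate the R alcohol, removed as (R)-1-[3,4,5-tris(benzyloxy)phenyl]prop-2-yn-1-yl acetate F5, and leave the S alcohol, which is compound 4; the route is rejoined there and step 2 is not needed.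

**Further compounds**

F1 | step 5 | (R)-3-[4-(benzyloxy)-2-bromophenyl]-1-[3,4,5-tris(benzyloxy)phenyl]prop-2-yn-1-ol | O[C@H](c1cc(OCc2ccccc2)c(OCc2ccccc2)c(OCc2ccccc2)c1)C#Cc1ccc(OCc2ccccc2)cc1Br
F2 | step 5 | (1S,2Z)-3-[4-(benzyloxy)-2-bromophenyl]-1-[3,4,5-tris(benzyloxy)phenyl]prop-2-en-1-ol | O[C@H](c1cc(OCc2ccccc2)c(OCc2ccccc2)c(OCc2ccccc2)c1)/C=C\c1ccc(OCc2ccccc2)cc1Br
F3 | step 9 | (2R,3S,4S)-7-(benzyloxy)-2-[3,4,5-tris(benzyloxy)phenyl]chromane-3,4-diol | c1(OCc3ccccc3)ccc2c(c1)O[C@H](c1cc(OCc3ccccc3)c(OCc3ccccc3)c(OCc3ccccc3)c1)[C@@H](O)[C@H]2O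
F4 | step 1 | racemic 1-[3,4,5-tris(benzyloxy)phenyl]prop-2-yn-1-ol | OC(c1cc(OCc2ccccc2)c(OCc2ccccc2)c(OCc2ccccc2)c1)C#C
F5 | step 1 | (R)-1-[3,4,5-tris(benzyloxy)phenyl]prop-2-yn-1-yl acetate | CC(=O)O[C@@H](c1cc(OCc2ccccc2)c(OCc2ccccc2)c(OCc2ccccc2)c1)C#C
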